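**Strategy.** The terpene half is read as a 2,3-seco-eudesmane (eudesmane numbering): natural (−)-β-elemene already holds C5, C7, C10 and all fifteen carbons. Everything rests on forging C2–C3 last, which closes the carbinol ring C10–C1–C2–C3–C4–C5. The key step exploits the isopropenyl group on C5 (C3=C4), which lies δ,ε to C2. Solvolysis of a primary C2 nosylate with π-participation gives the tertiary C4 cation, and water enters anti to the axial C10 methyl. One operation makes the ring, the C4–O bond and the C4 stereocentre. The precursor is a 1-chromenyl-2,3-seco-eudesmatriene, assembled from a β-elemene-derived aldehyde and 5,7,8-trimethoxyflavylium by enamine catalysis.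

Key step: step 7

Remark: atom numbers are eudesmane numbers (C1 carries the chromene, C4 the hydroxyl, C5 and C10 are the ring-fusion atoms, C7 carries the isopropenyl group); primed numbers are chromene atoms. Natural (−)-β-elemene (1S,2S,4R) and wogonin are assumed to be commercial. CIP descriptors in the names change where substituent priorities change; the SMILES strings are authoritative.

**Step 1**
Reactants: 1 wogonin
Product: 2 5,7,8-trimethoxyflavone
Conditions: MeI (excess), K2CO3, DMF, 50 °C
Reagents that add atoms: iodomethane, CI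
Why: Williamson ether synthesis; carbonate deprotonates both phenols (the chelated 5-OH needs heat and excess MeI) and each phenoxide is methylated by SN2.

**Step 2**
Reactants: 2 5,7,8-trimethoxyflavone
Product: 4 5,7,8-trimethoxyflavylium tetrafluoroborate, via flav-2-en-4-ol 3 (not isolated)
Conditions: DIBAL-H, THF, −78 → 0 °C; Rochelle salt work-up; then HBF4·OEt2, Et2O, 0 °C (salt precipitates)
Reagents that add atoms: tetrafluoroboric acid (diethyl etherate), [H+].F[B-](F)(F)F
Why: 1,2-hydride reduction of the vinylogous ester carbonyl followed by acid ionisation of the allylic, benzylic 4-carbinol, the usual flavone-to-flavylium conversion, driven by aromatisation to the benzopyrylium ring.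

**Step 3**
Reactants: 5 (−)-β-elemene
Product: 7 2-[(1S,2S,4R)-1-methyl-2,4-di(prop-1-en-2-yl)cyclohexyl]ethan-1-ol, via alkyl catecholboronate 6 (not isolated)
Conditions: catecholborane (1.1 equiv), RhCl(PPh3)3 (2 mol %), THF, 0 °C → rt; then NaOH, H2O2, 0 °C
Reagents that add atoms: hydrogen peroxide, OO
Why: Rhodium-catalysed hydroboration is much more sensitive to alkene substitution than the uncatalysed reaction, so the monosubstituted vinyl group should react anti-Markovnikov in preference to both 1,1-disubstituted isopropenyl groups; C–B oxidation then gives the primary alcohol and no stereocentre is touched.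

**Step 4**
Reactants: 7 2-[(1S,2S,4R)-1-methyl-2,4-di(prop-1-en-2-yl)cyclohexyl]ethan-1-ol
Product: 8 2-[(1S,2S,4R)-1-methyl-2,4-di(prop-1-en-2-yl)cyclohexyl]acetaldehyde
Conditions: Dess–Martin periodinane, pyridine, CH2Cl2, 0 °C → rt; used at once
Reagents that add atoms: none
Why: Dess–Martin oxidation stops at the aldehyde under buffered conditions that should leave the three alkenes alone and avoid acid-triggered carbonyl-ene closure of the ene-capable aldehyde.

**Step 5**
Reactants: 8 2-[(1S,2S,4R)-1-methyl-2,4-di(prop-1-en-2-yl)cyclohexyl]acetaldehyde; 4 5,7,8-trimethoxyflavylium tetrafluoroborate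
Product: 11 (2S)-2-[(1R,2S,4R)-1-methyl-2,4-di(prop-1-en-2-yl)cyclohexyl]-2-[(4S)-5,7,8-trimethoxy-2-phenyl-4H-chromen-4-yl]ethan-1-ol, via E-enamine 9 (not isolated), via α-chromenyl aldehyde 10 (not isolated)
Conditions: 8 (1.2 equiv), (2S,5S)-5-benzyl-2-tert-butyl-3-methylimidazolidin-4-one·TFA (20 mol %), 2,6-lutidine (1.1 equiv), MeCN (2 equiv H2O), −20 °C; then NaBH4, MeOH, −20 → 0 °C
Reagents that add atoms: none
Why: Enamine-catalysed SN1-type α-alkylation of an aldehyde by a stabilised carbenium ion, which is attacked at C4′ as by other soft carbon nucleophiles: the benzyl group should shield the Re face of E-enamine 9 so that C1 is set by Si-face attack, C4′ is expected to be set by an open transition state that keeps the quaternary C10 anti to the peri-methoxylated benzo ring, the isopropenyl groups are far weaker nucleophiles and should not compete, and the borohydride quench fixes the epimerisable aldehyde 10 as alcohol 11.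

**Step 6**
Reactants: 11 (2S)-2-[(1R,2S,4R)-1-methyl-2,4-di(prop-1-en-2-yl)cyclohexyl]-2-[(4S)-5,7,8-trimethoxy-2-phenyl-4H-chromen-4-yl]ethan-1-ol
Product: 12 4-nitrobenzenesulfonate (nosylate) of 11
Conditions: 4-nitrobenzenesulfonyl chloride, Et3N, DMAP (cat.), CH2Cl2, 0 °C; used crude
Reagents that add atoms: 4-nitrobenzenesulfonyl chloride, O=S(=O)(Cl)c1ccc(cc1)[N+](=O)[O-]
Why: DMAP-catalysed sulfonylation of the β-branched primary alcohol installs the classical leaving group of solvolytic olefin cyclisations without touching any stereocentre.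

**Step 7**
Reactants: 12 4-nitrobenzenesulfonate (nosylate) of 11
Product: 14 target 1β-[(4S)-5,7,8-trimethoxy-2-phenyl-4H-chromen-4-yl]eudesm-11-en-4α-ol, via C4 tertiary cation 13 (not isolated)
Conditions: (CF3)2CHOH/H2O 4:1, 2,6-lutidine (2 equiv), 50 °C
Reagents that add atoms: water, O
Why: In the ionising, weakly nucleophilic medium the nosylate should leave with anchimeric assistance from the C3=C4 π bond of the isopropenyl group on C5, so that C2–C3 forms as C2–O breaks and the charge lands on tertiary C4 (cation 13), which water then captures. The closest known reaction type is the classical solvolytic cation–olefin cyclisation of δ,ε-unsaturated primary arenesulfonates, here run in the elemane-to-eudesmane direction. The six-membered ring closes through a chair transition state, 6-endo-trig at the alkene and exo-tet at C2, with the C1 chromenyl group equatorial; the trans ring fusion is preset because C5 and C10 are already stereocentres whose two arms are diequatorial on the existing cyclohexane. The only new stereocentre, C4, is controlled by the axial C10 methyl, which blocks the β face so that water should add equatorially from the α face (4α-OH, 4β-CH3). The step needs chemoselectivity between the two isopropenyl groups and capture of the cation over proton loss: only the C5 isopropenyl can reach C2 (the C7 one is remote), the enol-ether alkene could only close a four-membered ring, and the water-rich medium favours hydration while lutidine protects the 4H-chromene from acid.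

**Compound list**

1 | wogonin (5,7-dihydroxy-8-methoxy-2-phenyl-4H-chromen-4-one) | COc1c(O)cc(O)c2c(=O)cc(-c3ccccc3)oc12 | starting material
2 | 5,7,8-trimethoxy-2-phenyl-4H-chromen-4-one (5,7,8-trimethoxyflavone) | COc1cc(OC)c2c(=O)cc(-c3ccccc3)oc2c1OC | intermediate
3 | 5,7,8-trimethoxy-2-phenyl-4H-chromen-4-ol (racemic flav-2-en-4-ol, not isolated) | COc1cc(OC)c2C(O)C=C(c3ccccc3)Oc2c1OC | intermediate
4 | 5,7,8-trimethoxy-2-phenylchromenylium (flavylium) tetrafluoroborate | COc1cc(OC)c2ccc(-c3ccccc3)[o+]c2c1OC.F[B-](F)(F)F | intermediate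
5 | (−)-β-elemene, (1S,2S,4R)-1-ethenyl-1-methyl-2,4-di(prop-1-en-2-yl)cyclohexane | C=C(C)[C@@H]1CC[C@@](C)(C=C)[C@@H](C1)C(C)=C | starting material
6 | 2-{2-[(1R,2S,4R)-1-methyl-2,4-di(prop-1-en-2-yl)cyclohexyl]ethyl}-1,3,2-benzodioxaborole (ring stereocentres as in 5, not isolated) | C=C(C)[C@@H]1CC[C@@](C)(CCB2Oc3ccccc3O2)[C@@H](C1)C(C)=C | intermediate
7 | 2-[(1S,2S,4R)-1-methyl-2,4-di(prop-1-en-2-yl)cyclohexyl]ethan-1-ol | C=C(C)[C@@H]1CC[C@@](C)(CCO)[C@@H](C1)C(C)=C | intermediate
8 | 2-[(1S,2S,4R)-1-methyl-2,4-di(prop-1-en-2-yl)cyclohexyl]acetaldehyde | C=C(C)[C@@H]1CC[C@@](C)(CC=O)[C@@H](C1)C(C)=C | intermediate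
9 | E-enamine of 8 with (2S,5S)-5-benzyl-2-tert-butyl-3-methylimidazolidin-4-one (N1 bonded to C2, C1=C2 E, ring stereocentres as in 8, not isolated) | C=C(C)[C@@H]1CC[C@@](C)(/C=C/N2[C@@H](Cc3ccccc3)C(=O)N(C)[C@H]2C(C)(C)C)[C@@H](C1)C(C)=C | intermediate
10 | (2S)-2-[(1R,2S,4R)-1-methyl-2,4-di(prop-1-en-2-yl)cyclohexyl]-2-[(4R)-5,7,8-trimethoxy-2-phenyl-4H-chromen-4-yl]acetaldehyde (C1 and C4′ arranged as in the target, not isolated) | C=C(C)[C@@H]1CC[C@@](C)([C@@H](C=O)[C@H]2C=C(c3ccccc3)Oc3c(OC)c(OC)cc(OC)c32)[C@@H](C1)C(C)=C | intermediate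
11 | (2S)-2-[(1R,2S,4R)-1-methyl-2,4-di(prop-1-en-2-yl)cyclohexyl]-2-[(4S)-5,7,8-trimethoxy-2-phenyl-4H-chromen-4-yl]ethan-1-ol | C=C(C)[C@@H]1CC[C@@](C)([C@@H](CO)[C@H]2C=C(c3ccccc3)Oc3c(OC)c(OC)cc(OC)c32)[C@@H](C1)C(C)=C | intermediate
12 | (2S)-2-[(1R,2S,4R)-1-methyl-2,4-di(prop-1-en-2-yl)cyclohexyl]-2-[(4S)-5,7,8-trimethoxy-2-phenyl-4H-chromen-4-yl]ethyl 4-nitrobenzenesulfonate | C=C(C)[C@@H]1CC[C@@](C)([C@@H](COS(=O)(=O)c2ccc(cc2)[N+](=O)[O-])[C@H]2C=C(c3ccccc3)Oc3c(OC)c(OC)cc(OC)c32)[C@@H](C1)C(C)=C | intermediate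
13 | 1β-[(4S)-5,7,8-trimethoxy-2-phenyl-4H-chromen-4-yl]eudesm-11-en-4-yl cation (5α-H, 7β-isopropenyl, 10β-CH3, not isolated) | C=C(C)[C@@H]1CC[C@]2(C)[C@@H](C1)[C+](C)CC[C@H]2[C@H]1C=C(c2ccccc2)Oc2c(OC)c(OC)cc(OC)c21 | intermediate
14 | (1S,4R,5R,7R,10S)-1-[(4S)-5,7,8-trimethoxy-2-phenyl-4H-chromen-4-yl]eudesm-11-en-4-ol (1β-chromenyl, 4α-OH, 4β-CH3, 5α-H, 7β-isopropenyl, 10β-CH3) | C=C(C)[C@@H]1CC[C@]2(C)[C@@H](C1)[C@](C)(O)CC[C@H]2[C@H]1C=C(c2ccccc2)Oc2c(OC)c(OC)cc(OC)c21 | target

**Step count.** Total: 7 steps. Longest linear sequence: 5 steps (5 → 7 → 8 → 11 → 12 → 14; the flavylium branch 1 → 2 → 4 joins at step 5 and is equally long).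

**Steps most likely to fail**

1. Step 7. The C4 cation may lose a proton to selinene-type dienes instead of adding water, or the sulfonate may be displaced at C2 without ring closure. The fallback closes the ring from the carbonyl oxidation level. It sets out from aldehyde 10, isolated by leaving out the borohydride quench of step 5. Aqueous-acid Prins cyclisation with hydration (0.3% H2SO4, THF/H2O, rt, the conditions that turn citronellal into p-menthane-3,8-diol) should let C3 attack the protonated C2 carbonyl in a largely aqueous medium and give 1β-chromenyl-eudesm-11-ene-2ξ,4α-diol F1. 1,1′-Thiocarbonyldiimidazole (DMAP, toluene, 60 °C) should derivatise only the secondary C2 hydroxyl and give the C2 O-(imidazol-1-ylthiocarbonyl) derivative F2. Barton–McCombie deoxygenation (Bu3SnH, AIBN, toluene, 90 °C) then removes the C2 oxygen, and the sequence comes back to the route at 14.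

2. Step 5. Facial selectivity at C1 or C4′ may be poor, or the hindered β-quaternary aldehyde may form its enamine too slowly. The fallback hands control to a covalent auxiliary and sets out from aldehyde 8. Pinnick oxidation (NaClO2, NaH2PO4, 2-methyl-2-butene, t-BuOH/H2O) gives 2-[(1S,2S,4R)-1-methyl-2,4-di(prop-1-en-2-yl)cyclohexyl]acetic acid F3. Pivaloyl chloride/Et3N (THF, −20 °C) gives the mixed pivalic anhydride F4, which acylates lithiated (S)-4-benzyloxazolidin-2-one to the N-acyl oxazolidinone F5. Its chlorotitanium Z-enolate (TiCl4, i-Pr2NEt, CH2Cl2, −78 °C) should be alkylated by flavylium salt 4 on the face away from the benzyl group (Si face of C1, SN1-type enolate alkylation by a stabilised cation) to give the C1-chromenyl imide F6. LiBH4 (Et2O/H2O, 0 °C) releases the auxiliary and the route is rejoined at alcohol 11.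

3. Step 3. The catalyst may lose chemoselectivity by hydroborating or isomerising an isopropenyl group. The fallback oxidises the vinyl group directly. It sets out from 5 and uses nitrite-modified aldehyde-selective Wacker oxidation (PdCl2(PhCN)2, CuCl2, AgNO2, t-BuOH/MeNO2, O2, rt), to which 1,1-disubstituted alkenes are inert, to give aldehyde 8, where the route is rejoined. No new compound is made (F0).

**Further compounds**

F1 | step 7 | 1β-[(4S)-5,7,8-trimethoxy-2-phenyl-4H-chromen-4-yl]eudesm-11-ene-2ξ,4α-diol (C2 epimers converge later) | C=C(C)[C@@H]1CC[C@]2(C)[C@@H](C1)[C@](C)(O)CC(O)[C@H]2[C@H]1C=C(c2ccccc2)Oc2c(OC)c(OC)cc(OC)c21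
F2 | step 7 | 2-O-(imidazol-1-ylthiocarbonyl) derivative of F1 | C=C(C)[C@@H]1CC[C@]2(C)[C@@H](C1)[C@](C)(O)CC(OC(=S)n1ccnc1)[C@H]2[C@H]1C=C(c2ccccc2)Oc2c(OC)c(OC)cc(OC)c21
F3 | step 5 | 2-[(1S,2S,4R)-1-methyl-2,4-di(prop-1-en-2-yl)cyclohexyl]acetic acid | C=C(C)[C@@H]1CC[C@@](C)(CC(=O)O)[C@@H](C1)C(C)=C
F4 | step 5 | mixed anhydride of F3 with pivalic acid | C=C(C)[C@@H]1CC[C@@](C)(CC(=O)OC(=O)C(C)(C)C)[C@@H](C1)C(C)=C
F5 | step 5 | (S)-4-benzyl-3-{2-[(1S,2S,4R)-1-methyl-2,4-di(prop-1-en-2-yl)cyclohexyl]acetyl}oxazolidin-2-one | C=C(C)[C@@H]1CC[C@@](C)(CC(=O)N2[C@@H](Cc3ccccc3)COC2=O)[C@@H](C1)C(C)=C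
F6 | step 5 | F5 carrying the 5,7,8-trimethoxy-2-phenyl-4H-chromen-4-yl group at C1 (C1 and C4′ arranged as in the target) | C=C(C)[C@@H]1CC[C@@](C)([C@@H](C(=O)N2[C@@H](Cc3ccccc3)COC2=O)[C@H]2C=C(c3ccccc3)Oc3c(OC)c(OC)cc(OC)c32)[C@@H](C1)C(C)=C
F0 | step 3 | none | none
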